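**Retrosynthetic overview**
- The target is 8-lavandulyl-3,5,7,2',4'-pentahydroxyflavone. The endgame is acidic removal of four MOM ethers, preceded by hydroxylation at C3 of a MOM-protected flavone (C3 lithiation, borylation, oxidation).
- Feature: ring C holds a single carbonyl carbon, C4, bonded to C4a of ring A and to C3, and its C2=C3 bond binds O1 and ring B at C2. Ring C therefore divides into an ortho-iodophenol (C4a–I, C8a–OH), carbon monoxide (C4) and an arylacetylene (C3, C2, ring B).
- Iodophenol: from phloroglucinol. A diethylcarbamate on the future O1 directs two ortho-metalations: iodination, Negishi attachment of the side chain from (R)-lavandulol, second iodination, then carbamate hydrolysis.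
- Alkyne: from 2,4-dihydroxybenzaldehyde by MOM protection and Ohira–Bestmann homologation.
- Ring order: rings A and B are purchased; ring C is the only ring formed, in the carbonylative annulation.

Key step: step 10

Assumption: (R)-lavandulol is bought as the single enantiomer. Its stereocentre is never a reacting centre; the descriptor changes from R (6–8) to S (9 onward) only because CH2OH, CH2I and CH2Zn rank above isopropenyl in the CIP order while CH2–aryl ranks below it.

In the names below, "(S)-lavandulyl" stands for (2S)-5-methyl-2-(prop-1-en-2-yl)hex-4-en-1-yl.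

**Step 1**
Reactants: 1 phloroglucinol
Product: 2 3,5-bis(methoxymethoxy)phenol
Conditions: MOMCl (2 equiv), iPr2NEt, DMF, 0 °C to rt
Reagents that add atoms: chloromethyl methyl ether (MOMCl), COCCl
Why: Williamson-type O-alkylation, statistical over three equivalent hydroxyls, so two equivalents of MOMCl should give the bis-ether as the main fraction, separable by chromatography from the mono- and tris-ethers.

**Step 2**
Reactants: 2 3,5-bis(methoxymethoxy)phenol
Product: 3 3,5-bis(methoxymethoxy)phenyl N,N-diethylcarbamate
Conditions: ClCONEt2, K2CO3, MeCN, reflux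
Reagents that add atoms: diethylcarbamoyl chloride, CCN(CC)C(Cl)=O
Why: O-carbamoylation (acyl substitution at the carbamoyl chloride) places the strongest oxygen-based directing group for ortho-metalation on the oxygen that will become O1.

**Step 3**
Reactants: 3 3,5-bis(methoxymethoxy)phenyl N,N-diethylcarbamate
Product: 5 2-iodo-3,5-bis(methoxymethoxy)phenyl N,N-diethylcarbamate, via aryllithium 4 (not isolated)
Conditions: s-BuLi, TMEDA, THF, −78 °C; then I2, THF, −78 °C to rt
Reagents that add atoms: iodine, II
Why: Directed ortho-metalation, in which the carbamate outranks OMOM as directing group, so the proton between OCONEt2 and OMOM should be removed in preference to the one between the two MOM ethers, and iodine traps 4 at −78 °C, below the onset of the anionic ortho-Fries shift.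

**Step 4**
Reactants: 6 (R)-lavandulol
Product: 7 (R)-lavandulyl iodide, (2R)-1-iodo-5-methyl-2-(prop-1-en-2-yl)hex-4-ene
Conditions: PPh3, I2, imidazole, CH2Cl2, 0 °C to rt
Reagents that add atoms: iodine, II
Why: Appel-type iodination displaces the activated primary hydroxyl by SN2 at C1, so the adjacent stereocentre is not involved and keeps its configuration.

**Step 5**
Reactants: 7 (R)-lavandulyl iodide; 5 2-iodo-3,5-bis(methoxymethoxy)phenyl N,N-diethylcarbamate
Product: 9 2-[(S)-lavandulyl]-3,5-bis(methoxymethoxy)phenyl N,N-diethylcarbamate, via (R)-lavandulylzinc iodide 8 (not isolated)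
Conditions: Zn (activated), LiCl, THF, 40 °C; then 5, Pd(OAc)2 (cat.), SPhos, THF, 50 °C
Reagents that add atoms: none
Why: Negishi coupling, in which zinc insertion into the primary C–I bond gives a homoallylic zinc reagent (a class that transmetalates readily) and the bulky, electron-rich ligand SPhos (2-dicyclohexylphosphino-2',6'-dimethoxybiphenyl) should make reductive elimination faster than β-hydride elimination; the stereocentre is β to zinc, takes no part in bond formation and is carried over unchanged.

**Step 6**
Reactants: 9 2-[(S)-lavandulyl]-3,5-bis(methoxymethoxy)phenyl N,N-diethylcarbamate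
Product: 11 2-iodo-6-[(S)-lavandulyl]-3,5-bis(methoxymethoxy)phenyl N,N-diethylcarbamate, via aryllithium 10 (not isolated)
Conditions: s-BuLi, TMEDA, THF, −78 °C; then ICH2CH2I, −78 °C to rt
Reagents that add atoms: 1,2-diiodoethane, ICCI
Why: Second directed ortho-metalation at the only remaining position ortho to the carbamate (again flanked by OMOM), which ring lithiation at −78 °C should reach faster than the branched benzylic CH2, and 1,2-diiodoethane delivers iodine without exposing the diene to free I2.

**Step 7**
Reactants: 11 2-iodo-6-[(S)-lavandulyl]-3,5-bis(methoxymethoxy)phenyl N,N-diethylcarbamate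
Product: 12 2-iodo-6-[(S)-lavandulyl]-3,5-bis(methoxymethoxy)phenol
Conditions: KOH, EtOH/H2O, reflux; then aq NH4Cl
Reagents that add atoms: none
Why: Alkaline hydrolysis of the aryl carbamate (acyl substitution) frees the phenol; MOM ethers, the aryl iodide and the diene are inert to hydroxide, and the near-neutral work-up keeps the acetals.

**Step 8**
Reactants: 13 2,4-dihydroxybenzaldehyde
Product: 14 2,4-bis(methoxymethoxy)benzaldehyde
Conditions: MOMCl (excess), iPr2NEt, CH2Cl2, 0 °C to reflux
Reagents that add atoms: chloromethyl methyl ether (MOMCl), COCCl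
Why: Williamson-type O-alkylation of both phenols, with excess reagent and heating because the 2-hydroxyl is hydrogen-bonded to the aldehyde.

**Step 9**
Reactants: 14 2,4-bis(methoxymethoxy)benzaldehyde
Product: 15 1-ethynyl-2,4-bis(methoxymethoxy)benzene
Conditions: dimethyl (1-diazo-2-oxopropyl)phosphonate, K2CO3, MeOH, rt
Reagents that add atoms: dimethyl (1-diazo-2-oxopropyl)phosphonate, CC(=O)C(=[N+]=[N-])P(=O)(OC)OC
Why: Seyferth–Gilbert homologation in its Ohira–Bestmann version converts the aryl aldehyde into the terminal alkyne under mild K2CO3/MeOH conditions, to which MOM ethers are stable.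

**Step 10**
Reactants: 12 2-iodo-6-[(S)-lavandulyl]-3,5-bis(methoxymethoxy)phenol; 15 1-ethynyl-2,4-bis(methoxymethoxy)benzene; 16 carbon monoxide
Product: 19 2-[2,4-bis(methoxymethoxy)phenyl]-5,7-bis(methoxymethoxy)-8-[(S)-lavandulyl]-4H-chromen-4-one, via ynone 17 (not isolated), via enaminone 18 (not isolated)
Conditions: PdCl2(PPh3)2 (5 mol%), CO (20 bar), Et2NH, 120 °C
Reagents that add atoms: none
Why: Zerovalent palladium, generated in situ from the divalent precatalyst PdCl2(PPh3)2, adds to the C4a–I bond of 12, CO inserts to give an aroylpalladium iodide (C4a–C4), and alkynylation by 15 forms C4–C3 and releases ynone 17; Et2NH then adds to C2 of 17 to give enaminone 18, and the C8a hydroxyl displaces the amine at C2 (O1–C2). The closest known reaction type is the palladium-catalysed carbonylative annulation of ortho-iodophenols with terminal arylacetylenes to flavones in a secondary amine. Ring C, the only ring formed, closes by 6-endo-trig oxa-Michael addition of the phenol oxygen to the enaminone followed by elimination of Et2NH. No stereocentre is created, and the side-chain stereocentre is remote from every reacting atom and is not exposed to acid, oxidant or strong base. The step needs CO insertion to precede alkynylation, which CO pressure secures against direct coupling and furan closure, and six- rather than five-membered closure, which the enaminone formed in neat Et2NH secures against the aurone pathway. Which oxygen becomes O1 is settled by the substrate, because the only free hydroxyl of 12 sits between the C–I carbon and the lavandulyl-bearing carbon while the other oxygen ortho to iodine is capped as a MOM ether.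

**Step 11**
Reactants: 19 2-[2,4-bis(methoxymethoxy)phenyl]-5,7-bis(methoxymethoxy)-8-[(S)-lavandulyl]-4H-chromen-4-one
Product: 22 2-[2,4-bis(methoxymethoxy)phenyl]-3-hydroxy-5,7-bis(methoxymethoxy)-8-[(S)-lavandulyl]-4H-chromen-4-one, via 3-lithioflavone 20 (not isolated), via lithium trimethoxyborate 21 (not isolated)
Conditions: LiN(iPr)2, THF, −78 °C; B(OMe)3, −78 to 0 °C; then AcOH, 30% aq H2O2, 0 °C to rt
Reagents that add atoms: hydrogen peroxide, OO
Why: Metalation–borylation–oxidation, in which C3–H (vinylic, α to the carbonyl, lithium held by the C4 oxygen) is the most acidic C–H of a 5,7-dialkoxyflavone, the C–B bond is oxidised with 1,2-shift of C3 to oxygen, and unactivated H2O2 at 0 °C should not epoxidise the isolated alkenes.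

**Step 12**
Reactants: 22 2-[2,4-bis(methoxymethoxy)phenyl]-3-hydroxy-5,7-bis(methoxymethoxy)-8-[(S)-lavandulyl]-4H-chromen-4-one
Product: 23 2-(2,4-dihydroxyphenyl)-3,5,7-trihydroxy-8-[(2S)-5-methyl-2-(prop-1-en-2-yl)hex-4-en-1-yl]-4H-chromen-4-one
Conditions: 3 M aq HCl, MeOH, 40 °C
Reagents that add atoms: none
Why: Acid-catalysed acetal exchange with methanol removes all four MOM groups as dimethoxymethane, with dilute acid and moderate temperature chosen so that acetal cleavage outpaces protonation of the side-chain alkenes; the stereocentre is not involved.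

**Compound list**
1 | phloroglucinol | Oc1cc(O)cc(O)c1 | starting material
2 | 3,5-bis(methoxymethoxy)phenol | COCOc1cc(O)cc(OCOC)c1 | intermediate
3 | 3,5-bis(methoxymethoxy)phenyl N,N-diethylcarbamate | CCN(CC)C(=O)Oc1cc(OCOC)cc(OCOC)c1 | intermediate
4 | 2-[(diethylcarbamoyl)oxy]-4,6-bis(methoxymethoxy)phenyllithium | CCN(CC)C(=O)Oc1cc(OCOC)cc(OCOC)c1[Li] | intermediate
5 | 2-iodo-3,5-bis(methoxymethoxy)phenyl N,N-diethylcarbamate | CCN(CC)C(=O)Oc1cc(OCOC)cc(OCOC)c1I | intermediate
6 | (R)-lavandulol, (2R)-5-methyl-2-(prop-1-en-2-yl)hex-4-en-1-ol | C=C(C)[C@@H](CC=C(C)C)CO | starting material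
7 | (R)-lavandulyl iodide, (2R)-1-iodo-5-methyl-2-(prop-1-en-2-yl)hex-4-ene | C=C(C)[C@@H](CC=C(C)C)CI | intermediate
8 | (R)-lavandulylzinc iodide, [(2R)-5-methyl-2-(prop-1-en-2-yl)hex-4-en-1-yl]zinc iodide | C=C(C)[C@@H](CC=C(C)C)C[Zn]I | intermediate
9 | 2-[(S)-lavandulyl]-3,5-bis(methoxymethoxy)phenyl N,N-diethylcarbamate | C=C(C)[C@@H](CC=C(C)C)Cc1c(OCOC)cc(OCOC)cc1OC(=O)N(CC)CC | intermediate
10 | 2-[(diethylcarbamoyl)oxy]-3-[(S)-lavandulyl]-4,6-bis(methoxymethoxy)phenyllithium | C=C(C)[C@@H](CC=C(C)C)Cc1c(OCOC)cc(OCOC)c([Li])c1OC(=O)N(CC)CC | intermediate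
11 | 2-iodo-6-[(S)-lavandulyl]-3,5-bis(methoxymethoxy)phenyl N,N-diethylcarbamate | C=C(C)[C@@H](CC=C(C)C)Cc1c(OCOC)cc(OCOC)c(I)c1OC(=O)N(CC)CC | intermediate
12 | 2-iodo-6-[(S)-lavandulyl]-3,5-bis(methoxymethoxy)phenol | C=C(C)[C@@H](CC=C(C)C)Cc1c(OCOC)cc(OCOC)c(I)c1O | intermediate
13 | 2,4-dihydroxybenzaldehyde | O=Cc1ccc(O)cc1O | starting material
14 | 2,4-bis(methoxymethoxy)benzaldehyde | O=Cc1ccc(OCOC)cc1OCOC | intermediate
15 | 1-ethynyl-2,4-bis(methoxymethoxy)benzene | C#Cc1ccc(OCOC)cc1OCOC | intermediate
16 | carbon monoxide | [C-]#[O+] | starting material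
17 | 3-[2,4-bis(methoxymethoxy)phenyl]-1-{2-hydroxy-3-[(S)-lavandulyl]-4,6-bis(methoxymethoxy)phenyl}prop-2-yn-1-one | C=C(C)[C@@H](CC=C(C)C)Cc1c(OCOC)cc(OCOC)c(C(=O)C#Cc2ccc(OCOC)cc2OCOC)c1O | intermediate
18 | 3-[2,4-bis(methoxymethoxy)phenyl]-3-(diethylamino)-1-{2-hydroxy-3-[(S)-lavandulyl]-4,6-bis(methoxymethoxy)phenyl}prop-2-en-1-one (alkene geometry not defined) | C=C(C)[C@@H](CC=C(C)C)Cc1c(OCOC)cc(OCOC)c(C(=O)C=C(N(CC)CC)c2ccc(OCOC)cc2OCOC)c1O | intermediate
19 | 2-[2,4-bis(methoxymethoxy)phenyl]-5,7-bis(methoxymethoxy)-8-[(S)-lavandulyl]-4H-chromen-4-one | C=C(C)[C@@H](CC=C(C)C)Cc1c(OCOC)cc(OCOC)c2c(=O)cc(-c3ccc(OCOC)cc3OCOC)oc12 | intermediate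
20 | 3-lithio derivative of flavone 19 | C=C(C)[C@@H](CC=C(C)C)Cc1c(OCOC)cc(OCOC)c2c(=O)c([Li])c(-c3ccc(OCOC)cc3OCOC)oc12 | intermediate
21 | lithium trimethoxy(flavon-3-yl)borate derived from 20 | C=C(C)[C@@H](CC=C(C)C)Cc1c(OCOC)cc(OCOC)c2c(=O)c([B-](OC)(OC)OC)c(-c3ccc(OCOC)cc3OCOC)oc12.[Li+] | intermediate
22 | 2-[2,4-bis(methoxymethoxy)phenyl]-3-hydroxy-5,7-bis(methoxymethoxy)-8-[(S)-lavandulyl]-4H-chromen-4-one | C=C(C)[C@@H](CC=C(C)C)Cc1c(OCOC)cc(OCOC)c2c(=O)c(O)c(-c3ccc(OCOC)cc3OCOC)oc12 | intermediate
23 | 2-(2,4-dihydroxyphenyl)-3,5,7-trihydroxy-8-[(2S)-5-methyl-2-(prop-1-en-2-yl)hex-4-en-1-yl]-4H-chromen-4-one | C=C(C)[C@@H](CC=C(C)C)Cc1c(O)cc(O)c2c(=O)c(O)c(-c3ccc(O)cc3O)oc12 | target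

**Step count**
Total steps: 12. Longest linear sequence: 9 steps (steps 1, 2, 3, 5, 6, 7, 10, 11, 12, from phloroglucinol).

**Steps most likely to fail**

1. Step 10. Alkynylation of the arylpalladium may run ahead of CO insertion, the ynone may close to a five-membered ring, or oxidative addition at the electron-rich, di-ortho-substituted iodide may be slow. The fallback builds ring C without CO and without palladium, setting out from 12 and 15. Alkyne 15 is deprotonated with n-BuLi and formylated with DMF to 3-[2,4-bis(methoxymethoxy)phenyl]prop-2-ynal F1. Iodophenol 12 is treated with n-BuLi (2 equiv, THF, −78 °C; phenoxide formation and iodine–lithium exchange) and added to F1, giving 3-[2,4-bis(methoxymethoxy)phenyl]-1-{2-hydroxy-3-[(S)-lavandulyl]-4,6-bis(methoxymethoxy)phenyl}prop-2-yn-1-ol F2 as both carbinol epimers. MnO2 in CH2Cl2 oxidises the benzylic propargylic alcohol, which returns to the route at ynone 17. Warming 17 with Et2NH in EtOH closes ring C through enaminone 18 to flavone 19.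

2. Step 5. β-Hydride elimination from the alkylpalladium intermediate (with loss or scrambling of the side chain), or slow zinc insertion or transmetalation at the hindered iodide, may erode the coupling. The fallback reverses the polarity and sets out from 3 and 6. (R)-Lavandulol 6 is converted with Tf2O and 2,6-lutidine in CH2Cl2 at −78 °C into (2R)-5-methyl-2-(prop-1-en-2-yl)hex-4-en-1-yl trifluoromethanesulfonate F3, which is used at once. Aryllithium 4, made from 3 as in step 3, is alkylated by F3 at −78 °C in an SN2 reaction, below the temperature of the anionic ortho-Fries shift. This returns to the route at 9 and bypasses 5, 7 and 8.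

3. Step 12. Protonation of the isopropenyl or prenyl double bond may compete with acetal cleavage, followed by ring closure of the side chain onto the neighbouring 7-hydroxyl or addition of methanol. The fallback sets out from 22 and cleaves the acetals under aprotic conditions by transfer to a soft nucleophile: ZnBr2 and n-PrSH in CH2Cl2 at 0 °C pass each CH2OMe unit to sulfur, without free Brønsted acid. It ends at 23 with no new intermediate.

**Further compounds**
F1 | step 10 | 3-[2,4-bis(methoxymethoxy)phenyl]prop-2-ynal | O=CC#Cc1ccc(OCOC)cc1OCOC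
F2 | step 10 | 3-[2,4-bis(methoxymethoxy)phenyl]-1-{2-hydroxy-3-[(S)-lavandulyl]-4,6-bis(methoxymethoxy)phenyl}prop-2-yn-1-ol (both carbinol epimers) | C=C(C)[C@@H](CC=C(C)C)Cc1c(OCOC)cc(OCOC)c(C(O)C#Cc2ccc(OCOC)cc2OCOC)c1O
F3 | step 5 | (2R)-5-methyl-2-(prop-1-en-2-yl)hex-4-en-1-yl trifluoromethanesulfonate | C=C(C)[C@@H](CC=C(C)C)COS(=O)(=O)C(F)(F)F
F0 | step 12 | none | none
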